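**Carrier split.** If this run is repeated, the number to follow is how the carrier divides between its spent and fresh forms, the fresh form being the one that meets starting material to make target.

starting material 0.050 M; salt in the second phase 0.0550 M; spent carrier 6.5 mM; time 6.0 min; volume of the second phase over the first 2.0

- amount of target and crystals together at 6.0 min, in percent of the starting material charged
- the change that raises the amount of target and crystals together at 6.0 min, in percent of the starting material charged most ("none" if none brings more than 2 percentage points) (spring / autumn / noon / none)
- amount of target and crystals together at 6.0 min, in percent of the starting material charged, after noon

- spring: doubling the amount of salt in the second phase, all else as stated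
- autumn: doubling the solubility in step 3, all else as stated
- noon: doubling the dissolution coefficient of step 3, all else as stated

- in percentages every species weighs as the starting material in it: one side product counts as two
- for target the crystals are counted in
- in the second phase: salt in the second phase, spent salt in the second phase; everything else is in the first
- charges count per volume of the first phase; a concentration in a rate is the amount of a species over the volume of its own phase; every rate counts per litre of the first phase
- as a solid, counted per litre of solution: crystals
- run time (flask): 6.0 min

    spent carrier + salt in the second phase ⇌ fresh carrier + spent salt in the second phase (K1 = 2.10, k1 = 36.3 L mol⁻¹ min⁻¹)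
    starting material + fresh carrier → target + spent carrier (k2 = 18.4 L mol⁻¹ min⁻¹)
    crystals ⇌ target, rate k3*(cs3 - [target]) while solid is left; crystals form when [target] > cs3 (cs3 = 1.1 mM, k3 = 2.54 min⁻¹)
    target + fresh carrier ⇌ isomer of the product + fresh carrier, rate k4*[target]*[fresh carrier] forward; the back reaction follows from the equilibrium constant (K4 = 0.34, k4 = 7.01 L mol⁻¹ min⁻¹)
    starting material + target → side product (k5 = 7.46 L mol⁻¹ min⁻¹)

**Both ends.** Spent carrier meets salt at the pseudo-first-order frequency 0.998 min⁻¹, the salt's own concentration being its charge over the volume ratio, and fresh carrier meets starting material at 0.920 min⁻¹. While no spent salt is present, a much quicker regeneration would leave the carrier fresh, and a much quicker consumption would leave it spent. Joining the ends gives the fresh share, the part of the carrier standing fresh when its changes of form balance, which is regeneration frequency over the sum of the frequencies that change the carrier's form, 52.0%; no spent salt is charged, so the way back adds nothing at the start but joins the sum later.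

**Hand reckoning.** This reckoning is my own, with charges held at their starting values. Target forms at 3.11 mM min⁻¹, which is 37.3% of the charge over the run. With crystals growing as fast as target forms, this reckoning puts dissolved target near 2.33 mM, and side product then takes 27.9% of what forms, leaving 26.9%.

**Three settings.** Spring, which doubles the salt, lifts the fresh share to 68.5%, worth about 8.5 percentage points by hand. Autumn, which doubles the solubility, lifts dissolved target to 3.43 mM in this reckoning, costing about 4.9 points. Noon, which doubles the dissolution coefficient, lowers it to 1.71 mM, gaining about 2.7 points, so by hand spring gains more than noon and is my choice.

**The forecast.** It gives 22.3% for the amount of target and crystals, spring as the best change and 23.5% after noon, starting from “The carrier sits about half regenerated”; its first figure lies below mine.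

**The simulation.** The flask gives 20.5%, and 21.6% after noon. Spring moves the answer by 8 points, autumn by −2.9 points and noon by 1 point, so the choice is spring.

**Share again.** At 6.00 min the flask's regeneration runs at 0.700 min⁻¹, against 0.622 min⁻¹ for consumption and 0.142 min⁻¹ for the way back, a fresh share of 47.8% beside the 48.0% of fresh carrier standing there. The neighbour flask charged with 0.026 M of spent carrier has these three frequencies at 0.289 min⁻¹, 0.294 min⁻¹ and 0.338 min⁻¹ at 6.00 min, a fresh share of 31.4% beside its 33.2% of fresh carrier.

The numbers of this flask are invented; no experiment stands behind them.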